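| flask | left-handed substrate | right-handed substrate | solid reagent | temperature | remark | time |
|---|---|---|---|---|---|---|
| birch | 0.010 M | 0.010 M | 0.044 M | 28 °C | run made earlier |  |
| ash | 0.040 M | 0.040 M | 0.044 M | 44 °C | run made earlier |  |
| dusk | 0.020 M | 0.020 M | 0.0440 M | 50 °C |  | 15 min |
| noon | 0.020 M | 0.020 M | 0.0440 M | 20 °C |  | 15 min |

| run | time / min | left-handed product / % | right-handed product / % | left-handed substrate / % |
|---|---|---|---|---|
| birch | 2.00 | 0.2 | 0.4 | 49.0 |
| birch | 3.00 | 0 | 0.2 | 48.6 |
| birch | 4.00 | 0 | 0 | 48.5 |
| birch | 8.00 | 0.8 | 0 | 46.9 |
| birch | 12.0 | 0.9 | 0 | 44.8 |
| birch | 20.0 | 2.7 | 0.4 | 42.5 |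
| birch | 30.0 | 6.2 | 0.9 | 35.7 |
| ash | 1.33 | 0.1 | 0 | 46.8 |
| ash | 2.50 | 0.9 | 0.3 | 46.8 |
| ash | 4.00 | 0.5 | 0 | 44.7 |
| ash | 5.00 | 0.7 | 0.9 | 42.2 |
| ash | 6.00 | 1.5 | 0 | 40.3 |
| ash | 8.00 | 2.2 | 1.2 | 38.2 |
| ash | 10.0 | 3.2 | 0.1 | 35.3 |

(readings scatter by 0.5 percentage points)

- coupling partner is single-handed; left-handed substrate and right-handed substrate are mirror images of each other, charged as a racemate, each of them at the stated concentration
- solid reagent is a solid; its amount is given per volume of the solution
- candidate steps: coupling partner + left-handed substrate -> left-handed product; coupling partner + right-handed substrate -> right-handed product; left-handed substrate <-> achiral form; right-handed substrate <-> achiral form; coupling partner <-> dormant form; solid reagent <-> coupling partner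
- at the start none of the solid reagent is in solution
- an excess is the difference of the two amounts in percent of their sum
- an excess is below zero if the other one leads
- the handed part of coupling partner does not stay in what it makes, so the products of the two hands are mirror images too

- the best flask by excess of left-handed product over right-handed product; "all alike" if 1.5 percentage points covers them all (dusk / noon / all alike)
- excess of left-handed product over right-handed product at the end, dusk
- excess of left-handed product over right-handed product at the end, noon

Left-handed product outran right-handed product at the last reading of both earlier runs, in birch with 6.2% against 0.9%, so I followed one molecule of coupling partner. At a fixed temperature and while c(left-handed substrate) equals c(right-handed substrate), its chance of taking either hand does not depend on how much partner has dissolved, so the excess should read the same throughout that stretch.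

I read it in two ways. The last reading gave 74.6% in birch, and pooling every reading of the run gave 70.1%, but the pool contains that last reading, so the two figures were no check on each other. In ash they parted, at 93.9% against 56.9%. In ash both cheated. The last ash reading of right-handed product, 0.1%, lies below the scatter of 0.5 percentage points, and pooling collects early readings that are never negative, so their noise only adds.

The 9 early right-handed readings, taken while left-handed product read at most 0.9%, averaged a floor of 0.2 points. I took the last two readings of each run, with that floor taken off each right-handed one. For birch I kept 9.89 as the selectivity factor, left-handed product made per right-handed product while both substrates stand equal, which is an excess of 81.6%. Ash gave 6.00, or 71.4%. Each sum of two readings carries 0.71 points of scatter, so I took the lead of birch, the colder run, over ash only as a direction, and I committed to noon, the colder flask, near 81.6% and dusk, the hotter, near 71.4%.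

The forecast, holding that “Selectivity therefore falls on heating”, named noon, with noon at 75% (62% to 87%) and dusk at 57% (45% to 68%), both lower than mine.

Noon gave 89.0% and dusk 82.8%, so noon was the better flask, and my figures stood 7.4 points and 11 points too low.

    coupling partner + left-handed substrate → left-handed product (k = 5.80 /M/min, Ea = 64.0 kJ/mol)
    coupling partner + right-handed substrate → right-handed product (k = 0.510 /M/min, Ea = 75.0 kJ/mol)
    left-handed substrate ⇌ achiral form (K = 1.70, k = 0.0640 /min, Ea = 88.0 kJ/mol, ΔH = −40.0 kJ/mol)
    right-handed substrate ⇌ achiral form (K = 1.70, k = 0.0640 /min, Ea = 88.0 kJ/mol, ΔH = −40.0 kJ/mol)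
    coupling partner ⇌ dormant form (K = 0.420, k = 0.00920 /min, Ea = 100 kJ/mol, ΔH = −53.0 kJ/mol)
    solid reagent ⇌ coupling partner, rate k6*(cs6 - [coupling partner]) while solid is left; crystals form when [coupling partner] > cs6 (solubility = 17.0 mM, k = 0.0280 /min)
    (constants at 50 °C)

Noon's conversion at the end was 4.43%. Divided by the selectivity factor read from birch, 9.89, noon's 1.09% of left-handed product gives 0.110% of right-handed product, against 0.0638% in the flask, and both right-handed figures lie below the scatter. Noon read at 10 min held left-handed substrate at 48.4% and right-handed substrate at 48.9%; its 0.522% of left-handed product over the same factor gives 0.0528%, against 0.0303% found, and its excess of left-handed product stood at 89.0%.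

The runs are calculated for substances that don't exist; noise was put on by code.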